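**Assumption:** 1,2,3,4-tetramethoxybenzene (1), methyl (E)-3-methoxyacrylate (9) and 2,6-dibromoanisole (12) are taken as purchasable starting materials.

## The problem

Target 24 is an achiral isoflavone. Its ring A (C4a, C5 to C8, C8a) is hexasubstituted: oxygen sits on five neighbouring carbons (O1 on C8a, methoxy on C8, C7 and C6, hydroxyl on C5) and the acyl carbon C4 on the sixth. Ring B is joined to C3 through C1', which is flanked by the 2'-methoxy group with the 3'-hydroxyl next to it; electrophilic substitution of guaiacol-type arenes does not give this 1,2,3-pattern. Two pairs of oxygens must be told apart: O5–H from the three methoxy groups of ring A, and O3'–H from O2'–CH3. There is no stereocenter, so the task is regiocontrol on two crowded benzene rings and the making of C4–C4a, O1–C8a, O1–C2 and C3–C1'. The pentaoxygenated ring A is easily oxidised to quinones and loses methyl groups under strong Lewis acids, and the pyranone ring opens with hydroxide, so hot Friedel–Crafts conditions and late aqueous base are best avoided.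

The feature the plan uses is this. C4a and C8a are neighbouring ring-A carbons that carry exactly an acyl carbon (C4) and an oxygen (O1), and the other four ring-A carbons C5 to C8 all carry oxygen. With O5 written as a methyl ether, ring A is symmetric about the axis through the midpoints of C4a–C8a and C6–C7. Ring A is therefore the symmetric aryne 3,4,5,6-tetramethoxybenzyne (21). The unit O1–C2H=C3(aryl)–C4=O of ring C is the carboxyl group and the two alkene carbons of a 2-aryl-3-methoxyacrylic acid (20). Afterwards the one methyl ether peri to the C4 carbonyl is the one that chelation singles out for removal.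

## Retrosynthesis

**24 from 23.** The O5–CH3 bond and the O3'–isopropyl bond are cut. Carrying O5 as a methyl ether makes ring A symmetric. The alternative, a free or differently protected O5, would need an unsymmetrical aryne with a regiochemical question. Precursor 23 has no free hydroxyl. The forward reaction must cleave one of four ring-A methyl ethers and the isopropyl ether but not O2'–CH3; chelation of BCl3 between the C4 carbonyl and O5, and the easy ionisation of a secondary alkyl ether, are expected to do this in one operation.

**23 from 8 and 20 (through 21 and 22).** Three bonds are cut: C8a–O1, C4a–C4 and O1–C2. The neighbouring cuts (only C4–C4a as in a Friedel–Crafts acylation, or only C3–C1' as in a cross-coupling) leave ring C to be made in separate steps. Cutting both ring-A bonds turns ring A into aryne 21, made in the flask from silyl triflate 8, and turns the rest into acid 20. Acid 20 already holds ring B, C2, C3, C4 and both ring-C oxygens at the right oxidation level. Because 21 is symmetric, the forward reaction needs no regiocontrol on the aryne. It needs the carboxylate to add through oxygen, the aryl anion to take the acyl group (giving 22), and the phenoxide of 22 to displace methoxide at the β-carbon.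

**20 from 19, and 19 from 16 and 11 (through 17 and 18).** The C3–C1' bond is cut at the stage of an open-chain acrylate, where C3 is an unhindered vinyl iodide carbon. Building the same acid from an arylacetic acid by formylation would first need a one-carbon homologation of the arene. Iodide 11 brings all three carbons at once. The forward reaction is a Negishi coupling of arylzinc 18 (from bromide 16 via aryllithium 17), followed by ester hydrolysis.

**16 from 15, and 15 from 12 (through 13 and 14).** The O3'–C3' bond is cut. The 2'-methoxy carbon of ring B lies between two carbons that must become C–O and C–C. In 2,6-dibromoanisole 12 these two carbons are equivalent, so one bromine–lithium exchange followed by borylation and oxidation gives phenol 15 with no regiochemical choice. The second bromine is kept for the C–C bond. Guaiacol derivatives would be substituted or lithiated on the wrong side.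

**11 from 9 (through 10).** The C–I bond is cut. Iodination of the enol ether 9 at the α-carbon and loss of acetic acid from adduct 10 give the vinyl iodide in one step.

**8 from 5, 5 from 4, and 4 from 1 (through 2, 3, 6 and 7).** The C–Si and O–S bonds of 8 go back to o-bromophenol 5 by the standard O-silylation, exchange and retro-Brook sequence (through 6 and 7). The C–Br bond of 5 is cut to phenol 4, which has a single free ring position. The C–O bond of 4 is cut to 1, whose two ring hydrogens are equivalent and each ortho to a methoxy group (through aryllithium 2 and boronate 3).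

## Roads not taken

**Alternative 1:** the deoxybenzoin route, the most obvious one. The cuts are C4–C4a and both bonds to C2. The forward key step is a Friedel–Crafts (or Hoesch) acylation of phenol 4 at its only free position with [2-methoxy-3-(propan-2-yloxy)phenyl]acetic acid A1 (BF3·OEt2, heat) to give deoxybenzoin A2. C2 is then inserted with DMF dimethyl acetal to reach 23. The chosen plan is preferred for three reasons:
- Ring C is made in two operations instead of one.
- The acylation needs hot Lewis acid on an oxidation-prone phenol, conditions that threaten the isopropyl ether and the methoxy group ortho to the new ketone.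
- A1 needs a homologation of bromide 16 no shorter than the path from 16 to 20, so nothing is saved in steps.

**Alternative 2:** cross-coupling at C3–C1'. The forward key step is a Suzuki–Miyaura coupling of 3-iodo-5,6,7,8-tetramethoxy-4H-chromen-4-one A3 with [2-methoxy-3-(propan-2-yloxy)phenyl]boronic acid A4. A3 would come from phenol 4 by C-acetylation, condensation with DMF dimethyl acetal and iodine-induced ring closure. The chosen plan is preferred for two reasons:
- Ring C is built first without ring B and then functionalised, which gives no gain in step count.
- The most hindered bond of the target is made last, between an iodide flanked by C2 and the C4 carbonyl and an ortho-alkoxy boronic acid prone to protodeboronation. In the chosen plan the same bond is made early on an unhindered vinyl iodide.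

**Alternative 3:** oxidative 1,2-aryl shift. The cut is C3–C1', with ring B reconnected to C2. The forward key step treats chalcone A5 (from a Claisen–Schmidt condensation) with Tl(NO3)3 (trivalent thallium) or PhI(OAc)2 in methanol. Ring B migrates through a phenonium ion to give acetal A6, which acid then closes to 23. The chosen plan is preferred for three reasons:
- The migrating ring carries an ortho substituent, and its 3'-oxygen is meta to the migrating carbon and so does not help the shift.
- The oxidant also meets the pentaoxygenated ring A, which is open to quinone formation.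
- It uses a stoichiometric toxic metal salt and is longer.

Key step: step 9

## Route

Step 1
Reactants: 1 1,2,3,4-tetramethoxybenzene
Product: 4 2,3,4,5-tetramethoxyphenol, via aryllithium 2 (not isolated), via dimethyl arylboronate 3 (not isolated)
Conditions: n-BuLi, TMEDA, THF, 0 °C; B(OMe)3, −78 °C to rt; then 30% H2O2, AcOH, 0 °C
Reagents that add atoms: hydrogen peroxide (OO)
Why: Directed ortho-lithiation; the two ring hydrogens of 1 are equivalent and each is ortho to a methoxy group. Borylation and boronate oxidation then put oxygen on that carbon.

Step 2
Reactants: 4 2,3,4,5-tetramethoxyphenol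
Product: 5 2-bromo-3,4,5,6-tetramethoxyphenol
Conditions: NBS (1.0 equiv), dry CH2Cl2, −20 °C, dark
Reagents that add atoms: N-bromosuccinimide (O=C1CCC(=O)N1Br)
Why: Electrophilic aromatic bromination; the only free ring position is ortho to the hydroxyl, so there is no regiochemical choice. Low temperature and exclusion of water should hold back oxidation to a quinone.

Step 3
Reactants: 5 2-bromo-3,4,5,6-tetramethoxyphenol
Product: 8 2,3,4,5-tetramethoxy-6-(trimethylsilyl)phenyl trifluoromethanesulfonate, via aryl trimethylsilyl ether 6 (not isolated), via lithium 2-(trimethylsilyl)phenoxide 7 (not isolated)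
Conditions: HMDS, THF, 65 °C, then evaporate; n-BuLi, THF, −78 °C; Tf2O, −78 °C to rt
Reagents that add atoms: hexamethyldisilazane (C[Si](C)(C)N[Si](C)(C)C); trifluoromethanesulfonic anhydride (O=S(=O)(OS(=O)(=O)C(F)(F)F)C(F)(F)F)
Why: O-silylation, bromine–lithium exchange and a 1,3 O-to-C silyl shift (retro-Brook rearrangement) put silicon on the carbon that bore bromine. The phenoxide is trapped as the triflate, the standard entry to o-silylaryl triflates.

Step 4
Reactants: 9 methyl (E)-3-methoxyacrylate
Product: 11 methyl (Z)-2-iodo-3-methoxyacrylate, via methyl 3-acetoxy-2-iodo-3-methoxypropanoate 10 (not isolated)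
Conditions: NIS, AcOH, CH2Cl2, rt; then Et3N, rt
Reagents that add atoms: N-iodosuccinimide (O=C1CCC(=O)N1I)
Why: Iodoacetoxylation of the enol ether followed by base-induced loss of acetic acid (addition–elimination). The elimination should give the more stable isomer with methoxy trans to the ester, which is the (Z)-iodide.

Step 5
Reactants: 12 2,6-dibromoanisole (1,3-dibromo-2-methoxybenzene)
Product: 15 3-bromo-2-methoxyphenol, via aryllithium 13 (not isolated), via dimethyl arylboronate 14 (not isolated)
Conditions: n-BuLi (1.0 equiv), THF, −78 °C; B(OMe)3, −78 °C to rt; then 30% H2O2, AcOH, 0 °C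
Reagents that add atoms: hydrogen peroxide (OO)
Why: Bromine–lithium exchange on the symmetric dibromide stops after one exchange, and lithium sits meta to the second bromine, so no aryne can form. Borylation and boronate oxidation turn that carbon into the phenol.

Step 6
Reactants: 15 3-bromo-2-methoxyphenol
Product: 16 1-bromo-2-methoxy-3-(propan-2-yloxy)benzene
Conditions: 2-bromopropane, K2CO3, DMF, 60 °C
Reagents that add atoms: 2-bromopropane (CC(C)Br)
Why: Williamson ether synthesis (SN2 on the phenoxide). The isopropyl ether should survive organolithium, fluoride and hydroxide and is cleaved by BCl3 in the last step.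

Step 7
Reactants: 16 1-bromo-2-methoxy-3-(propan-2-yloxy)benzene; 11 methyl (Z)-2-iodo-3-methoxyacrylate
Product: 19 methyl (E)-3-methoxy-2-[2-methoxy-3-(propan-2-yloxy)phenyl]prop-2-enoate, via aryllithium 17 (not isolated), via arylzinc chloride 18 (not isolated)
Conditions: n-BuLi, THF, −78 °C; ZnCl2, −78 to 0 °C; 11, Pd(PPh3)4 (5 mol %), THF, rt to 50 °C
Reagents that add atoms: none
Why: Bromine–lithium exchange, transmetalation to zinc and Negishi coupling under zerovalent palladium. Oxidative addition and reductive elimination go with retention at the vinyl iodide, so methoxy stays trans to the ester ((E)-19), and the organozinc tolerates the ester.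

Step 8
Reactants: 19 methyl (E)-3-methoxy-2-[2-methoxy-3-(propan-2-yloxy)phenyl]prop-2-enoate
Product: 20 (E)-3-methoxy-2-[2-methoxy-3-(propan-2-yloxy)phenyl]prop-2-enoic acid
Conditions: LiOH·H2O, THF/MeOH/H2O, rt; then cold 1 M HCl to pH 3
Reagents that add atoms: lithium hydroxide ([Li+].[OH-])
Why: Saponification of the methyl ester (acyl substitution by hydroxide). The β-methoxyacrylate is a vinylogous carbonate, so conjugate addition of hydroxide is slow at room temperature, and mild cold acidification spares the enol ether.

Step 9
Reactants: 8 2,3,4,5-tetramethoxy-6-(trimethylsilyl)phenyl trifluoromethanesulfonate; 20 (E)-3-methoxy-2-[2-methoxy-3-(propan-2-yloxy)phenyl]prop-2-enoic acid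
Product: 23 5,6,7,8-tetramethoxy-3-[2-methoxy-3-(propan-2-yloxy)phenyl]-4H-chromen-4-one, via 3,4,5,6-tetramethoxybenzyne 21 (not isolated), via o-hydroxyaryl β-methoxyvinyl ketone 22 (not isolated)
Conditions: 8 (1.5 equiv), CsF (4 equiv), THF, 125 °C, sealed tube
Reagents that add atoms: none
Why: Proposed new method: fluoride removes the silyl group of 8 and triflate leaves, giving the symmetric aryne 21, whose two triple-bond carbons are equivalent and each flanked by a methoxy group that activates them inductively, so no regiochemical question arises. The carboxylate of 20 adds through oxygen; the aryl anion formed beside the new C–O bond is stabilised by the flanking methoxy group and attacks the ester carbonyl 1,3 through a four-membered transition state (an anionic Fries-type O-to-C acyl shift), which gives the phenoxide of 22. This phenoxide closes ring C by 6-endo-trig conjugate addition to the β-methoxy enone and loss of methoxide, so that C8a–O1, C4a–C4 and O1–C2 are all made in one flask. The closest known reaction type is the insertion of arynes into the C–O bond of carboxylic acids under CsF, which gives o-hydroxyaryl ketones and, with acrylic or arylpropiolic acids, 4-chromanones or flavones by the same phenoxide conjugate addition; new here are the β-alkoxy leaving group, which turns the addition into an addition–elimination, and the fully substituted aryne. No stereocenter is formed. The step needs acyl transfer to win over protonation of the aryl anion (aprotic medium, excess CsF binding the acid proton as bifluoride) and carbonyl attack to win over attack at the β-carbon, which would give the isomeric 3-arylcoumarin; the preferred Z conformation of the aryl ester holds the carbonyl carbon and not the β-carbon next to the anion, and the β-methoxy group lowers the electrophilicity of that carbon.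

Step 10
Reactants: 23 5,6,7,8-tetramethoxy-3-[2-methoxy-3-(propan-2-yloxy)phenyl]-4H-chromen-4-one
Product: 24 5,3'-dihydroxy-6,7,8,2'-tetramethoxyisoflavone (5-hydroxy-3-(3-hydroxy-2-methoxyphenyl)-6,7,8-trimethoxy-4H-chromen-4-one)
Conditions: BCl3 (1 M in CH2Cl2, about 4 equiv), CH2Cl2, −78 to 0 °C; then aq. NaHCO3/MeOH
Reagents that add atoms: none
Why: Lewis acid ether cleavage. BCl3 chelated between the C4 carbonyl and O5 delivers chloride only to the 5-O-methyl group, since the other ring-A methyl ethers and O2'–CH3 have no such chelate. The secondary isopropyl ether ionises far faster than a methyl ether, and aqueous work-up hydrolyses the boron chelate.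

## Compound list

1 | 1,2,3,4-tetramethoxybenzene | COc1ccc(OC)c(OC)c1OC | starting material
2 | (2,3,4,5-tetramethoxyphenyl)lithium | [Li]c1cc(OC)c(OC)c(OC)c1OC | intermediate
3 | dimethyl (2,3,4,5-tetramethoxyphenyl)boronate | COB(OC)c1cc(OC)c(OC)c(OC)c1OC | intermediate
4 | 2,3,4,5-tetramethoxyphenol | COc1cc(O)c(OC)c(OC)c1OC | intermediate
5 | 2-bromo-3,4,5,6-tetramethoxyphenol | COc1c(Br)c(O)c(OC)c(OC)c1OC | intermediate
6 | (2-bromo-3,4,5,6-tetramethoxyphenoxy)trimethylsilane | COc1c(Br)c(O[Si](C)(C)C)c(OC)c(OC)c1OC | intermediate
7 | lithium 2,3,4,5-tetramethoxy-6-(trimethylsilyl)phenoxide | COc1c([Si](C)(C)C)c(O[Li])c(OC)c(OC)c1OC | intermediate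
8 | 2,3,4,5-tetramethoxy-6-(trimethylsilyl)phenyl trifluoromethanesulfonate | COc1c([Si](C)(C)C)c(OS(=O)(=O)C(F)(F)F)c(OC)c(OC)c1OC | intermediate
9 | methyl (E)-3-methoxyacrylate | CO/C=C/C(=O)OC | starting material
10 | methyl 3-acetoxy-2-iodo-3-methoxypropanoate (mixture of diastereomers, racemic) | COC(OC(C)=O)C(I)C(=O)OC | intermediate
11 | methyl (Z)-2-iodo-3-methoxyacrylate | CO/C=C(\I)C(=O)OC | intermediate
12 | 2,6-dibromoanisole (1,3-dibromo-2-methoxybenzene) | COc1c(Br)cccc1Br | starting material
13 | (3-bromo-2-methoxyphenyl)lithium | COc1c(Br)cccc1[Li] | intermediate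
14 | dimethyl (3-bromo-2-methoxyphenyl)boronate | COB(OC)c1cccc(Br)c1OC | intermediate
15 | 3-bromo-2-methoxyphenol | COc1c(O)cccc1Br | intermediate
16 | 1-bromo-2-methoxy-3-(propan-2-yloxy)benzene | COc1c(Br)cccc1OC(C)C | intermediate
17 | [2-methoxy-3-(propan-2-yloxy)phenyl]lithium | COc1c([Li])cccc1OC(C)C | intermediate
18 | chloro[2-methoxy-3-(propan-2-yloxy)phenyl]zinc | COc1c([Zn]Cl)cccc1OC(C)C | intermediate
19 | methyl (E)-3-methoxy-2-[2-methoxy-3-(propan-2-yloxy)phenyl]prop-2-enoate | CO/C=C(/C(=O)OC)c1cccc(OC(C)C)c1OC | intermediate
20 | (E)-3-methoxy-2-[2-methoxy-3-(propan-2-yloxy)phenyl]prop-2-enoic acid | CO/C=C(/C(=O)O)c1cccc(OC(C)C)c1OC | intermediate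
21 | 3,4,5,6-tetramethoxybenzyne | COC1=C(OC)C(OC)=C(OC)C#C1 | intermediate
22 | (E)-1-(2-hydroxy-3,4,5,6-tetramethoxyphenyl)-3-methoxy-2-[2-methoxy-3-(propan-2-yloxy)phenyl]prop-2-en-1-one (formed as its phenoxide) | CO/C=C(/C(=O)c1c(O)c(OC)c(OC)c(OC)c1OC)c1cccc(OC(C)C)c1OC | intermediate
23 | 5,6,7,8-tetramethoxy-3-[2-methoxy-3-(propan-2-yloxy)phenyl]-4H-chromen-4-one | CC(C)Oc1cccc(-c2coc3c(OC)c(OC)c(OC)c(OC)c3c2=O)c1OC | intermediate
24 | 5,3'-dihydroxy-6,7,8,2'-tetramethoxyisoflavone | COc1c(O)cccc1-c1coc2c(OC)c(OC)c(OC)c(O)c2c1=O | target

## Step count and risk

Total step count: 10.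
Longest linear sequence: 6 steps (5, 6, 7, 8, 9, 10). Steps 1 to 3 and step 4 are side branches that join at steps 9 and 7.

**Step 9 (key step, Proposed new method).** Three processes are most likely to go wrong. The aryl anion may be protonated after O-arylation, which stops the sequence at the O–H insertion stage. The hindered, electron-rich aryne may be captured slowly and be consumed by the released methoxide instead. The anion may add to the β-carbon instead of the carbonyl. The fallback uses known chemistry and reaches the same aryl anion without an aryne. It sets out from bromophenol 5 and acid 20. Steglich esterification (EDC, DMAP, CH2Cl2) gives 2-bromo-3,4,5,6-tetramethoxyphenyl (E)-3-methoxy-2-[2-methoxy-3-(propan-2-yloxy)phenyl]prop-2-enoate F1. Bromine–lithium exchange with t-BuLi in THF at −100 °C, where no proton source is present, triggers the 1,3 O-to-C acyl shift (an anionic Fries rearrangement started by halogen–metal exchange) to the lithium salt of 22. On warming this closes with loss of methoxide, and the route is rejoined at 23.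

**Step 2.** The electron-rich phenol may be oxidised (oxidative loss of the methyl ether para to the hydroxyl, leading to a quinone) in competition with ring bromination. The fallback avoids both the free phenol and the bromination. It sets out from 1. Directed ortho-lithiation (n-BuLi, TMEDA) and quenching with Me3SiCl give trimethyl(2,3,4,5-tetramethoxyphenyl)silane F2. A second directed ortho-lithiation at the only remaining ring hydrogen (s-BuLi, TMEDA), then B(OMe)3 and H2O2/NaOH, give 2,3,4,5-tetramethoxy-6-(trimethylsilyl)phenol F3. Triflation (Tf2O, pyridine) brings the route back at 8.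

**Step 7.** Transmetalation and coupling of the ortho-methoxy arylzinc may be slow, so that reduction or homocoupling of the vinyl iodide takes over. The fallback builds the acrylate on the arene instead of coupling it. It sets out from 16. Palladium-catalysed coupling with the Reformatsky reagent BrZnCH2CO2t-Bu (Pd(dba)2, P(t-Bu)3, THF) gives tert-butyl [2-methoxy-3-(propan-2-yloxy)phenyl]acetate F4. Claisen formylation (NaH, HCO2Me) and O-methylation of the enolate (Me2SO4) give tert-butyl (E)-3-methoxy-2-[2-methoxy-3-(propan-2-yloxy)phenyl]prop-2-enoate F5. CF3CO2H in CH2Cl2 removes the tert-butyl group and the route is rejoined at 20, which also bypasses step 8.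

**Step 10.** Over-demethylation is the risk: once boron is bound to O5 or O3', it can deliver chloride to the neighbouring 6- or 2'-methoxy group. The fallback separates the two unmaskings into two mechanistically different operations with an isolable intermediate. It sets out from 23. Concentrated HCl in ethanol at reflux cleaves only the hydrogen-bonded, carbonyl-activated 5-O-methyl group (acid-assisted SN2 by chloride) and gives 5-hydroxy-6,7,8-trimethoxy-3-[2-methoxy-3-(propan-2-yloxy)phenyl]-4H-chromen-4-one F6. A limited amount of BCl3 at −78 °C then removes only the isopropyl group and gives 24.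

## Further compounds

F1 | step 9 | 2-bromo-3,4,5,6-tetramethoxyphenyl (E)-3-methoxy-2-[2-methoxy-3-(propan-2-yloxy)phenyl]prop-2-enoate | CO/C=C(/C(=O)Oc1c(Br)c(OC)c(OC)c(OC)c1OC)c1cccc(OC(C)C)c1OC
F2 | step 2 | trimethyl(2,3,4,5-tetramethoxyphenyl)silane | COc1cc([Si](C)(C)C)c(OC)c(OC)c1OC
F3 | step 2 | 2,3,4,5-tetramethoxy-6-(trimethylsilyl)phenol | COc1c(OC)c(OC)c(O)c([Si](C)(C)C)c1OC
F4 | step 7 | tert-butyl [2-methoxy-3-(propan-2-yloxy)phenyl]acetate | COc1c(CC(=O)OC(C)(C)C)cccc1OC(C)C
F5 | step 7 | tert-butyl (E)-3-methoxy-2-[2-methoxy-3-(propan-2-yloxy)phenyl]prop-2-enoate | CO/C=C(/C(=O)OC(C)(C)C)c1cccc(OC(C)C)c1OC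
F6 | step 10 | 5-hydroxy-6,7,8-trimethoxy-3-[2-methoxy-3-(propan-2-yloxy)phenyl]-4H-chromen-4-one | CC(C)Oc1cccc(-c2coc3c(OC)c(OC)c(OC)c(O)c3c2=O)c1OC
A1 | alternative 1 | [2-methoxy-3-(propan-2-yloxy)phenyl]acetic acid | COc1c(CC(=O)O)cccc1OC(C)C
A2 | alternative 1 | 1-(2-hydroxy-3,4,5,6-tetramethoxyphenyl)-2-[2-methoxy-3-(propan-2-yloxy)phenyl]ethan-1-one | COc1c(CC(=O)c2c(O)c(OC)c(OC)c(OC)c2OC)cccc1OC(C)C
A3 | alternative 2 | 3-iodo-5,6,7,8-tetramethoxy-4H-chromen-4-one | COc1c(OC)c(OC)c2c(=O)c(I)coc2c1OC
A4 | alternative 2 | [2-methoxy-3-(propan-2-yloxy)phenyl]boronic acid | COc1c(B(O)O)cccc1OC(C)C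
A5 | alternative 3 | (E)-1-(2-hydroxy-3,4,5,6-tetramethoxyphenyl)-3-[2-methoxy-3-(propan-2-yloxy)phenyl]prop-2-en-1-one | COc1c(/C=C/C(=O)c2c(O)c(OC)c(OC)c(OC)c2OC)cccc1OC(C)C
A6 | alternative 3 | 1-(2-hydroxy-3,4,5,6-tetramethoxyphenyl)-3,3-dimethoxy-2-[2-methoxy-3-(propan-2-yloxy)phenyl]propan-1-one (racemic) | COc1c(C(C(OC)OC)C(=O)c2c(O)c(OC)c(OC)c(OC)c2OC)cccc1OC(C)C
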